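The earlier runs and the new flask stem from a simulated flask with made-up constants; scatter was added.

Free catalyst turns starting material into open intermediate and takes that up as catalyst intermediate, from which reagent releases target and free catalyst, so target trails catalyst intermediate by a lag, an induction period.

| flask | starting material | reagent | free catalyst | remark |
|---|---|---|---|---|
| birch | 1.5 M | 1.65 M | 3.8 mM | run made earlier |
| larch | 1.5 M | 1.65 M | 15 mM | run made earlier |
| flask | 1.5 M | 1.65 M | 7.5 mM |  |

| run | time / min | target / % | starting material / % |
|---|---|---|---|
| birch | 0.833 | 0.1 | 97.5 |
| birch | 2.50 | 0.9 | 91.6 |
| birch | 4.00 | 0.9 | 87.2 |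
| birch | 6.00 | 2.4 | 82.8 |
| birch | 10.0 | 5.7 | 75.0 |
| birch | 12.0 | 6.2 | 71.4 |
| larch | 2.00 | 4.0 | 78.0 |
| larch | 4.00 | 10.4 | 64.5 |
| larch | 6.00 | 18.1 | 54.3 |
| larch | 8.00 | 25.1 | 47.2 |
| larch | 10.0 | 31.6 | 40.4 |
| larch | 12.0 | 37.4 | 35.3 |

(readings scatter by 0.3 percentage points)

- what was read earlier has a scatter of 0.3 percentage points, one standard deviation
- steps thought possible: starting material + free catalyst -> free catalyst + open intermediate; free catalyst + open intermediate <-> catalyst intermediate; reagent + catalyst intermediate -> free catalyst + target; free catalyst -> spent catalyst
- no earlier run changes the charge of reagent; that part of a forecast is a guess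

- apparent order in free catalyst when 5.0% of the starting material are converted (percent change of the rate of making target for one percent more free catalyst charged)
- factor on the rate of making target when 5.0% of the starting material are converted if reagent is charged twice over

The birch run loses 8.40% of its starting material in 2.50 min, and that step carries free catalyst, so the flask should reach 5.0% conversion after 0.741 min. The late slope of ln(starting material) in the larch run, set against the early one in the birch run, reads free catalyst at 48.7% of the charge near 12.0 min. If the remainder is counted as catalyst intermediate and its use is taken as first order in reagent, which is a guess because no run varies reagent, the target slope gives the settling time, the life of one catalyst intermediate with reagent as charged, of 0.121 min.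

Because this is shorter than the time to 5.0% conversion, the rate there goes as catalyst charged times one minus the lag share, settling time over elapsed time, here 16.4%. Elapsed time shrinks as catalyst grows, so this reckoning, not the forecast's, gives an order of 0.804, and reagent charged twice over, cutting the settling time to half, gives a factor of 1.10. The forecast stands higher on the order at 0.92 and higher on the factor at 1.15, with “rate scales with catalyst, less a roughly 10% lag correction”.

The flask gives an order of 0.87 and a factor of 1.14.

    starting material + free catalyst → free catalyst + open intermediate (k = 0.180 /M/s)
    free catalyst + open intermediate ⇌ catalyst intermediate (K = 61.0 /M, k = 0.310 /M/s)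
    reagent + catalyst intermediate → free catalyst + target (k = 0.0960 /M/s)
    free catalyst → spent catalyst (k = 2.90 × 10⁻⁴ /s)

The settling time of 0.121 min, an estimate for reagent as charged, stretches to 0.166 min with 73% of the reagent left in the flask at the marked time of 20.0 min, which gives an estimated lag share of 0.830%, and in the flask at that moment catalyst intermediate is made at 1.00 times the rate at which it is used up, each step taken net.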